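**Retrosynthetic overview**
1. Target 26 comes from 25 (C19 deacetylation) and 24 (C7 oxidation). The key step makes 24 from hydroxy alkynyl oxirane 22: Ph3PAuNTf2 closes the tetrahydrofuran (O9–C13, inversion at C13) and the 2,3-dihydrofuran (O16–C15) in one operation.
2. 22 comes from 8-ene 20 by α-epoxidation and 7β-acetate-assisted trans-diaxial opening (sets 8β-OAc and 9α-OH). The alkynyl oxirane comes from Sharpless epoxidation (sets C13) and Colvin homologation of allylic alcohol 17.
3. 17 comes from allylic triacetate 13 and the cuprate of dilithiated methallyl alcohol 14; 13 comes from enone 11 and decalin aldehyde 9.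
4. 9 comes from polyenal 7 by organo-SOMO radical-cation bicyclization (C5, C10) and C4 methylation; 7 comes from geranyl acetate 1 and 2-(3-chloropropyl)-1,3-dioxolane 4.
5. Ring order: rings A and B together (step 5), then the two oxygen rings together (step 16).

Assumptions: bicyclic compounds carry labdane numbering (C17 on C8, C18 α and C19 β on C4, C20 on C10, side chain C11–C16 on C9); the imidazolidinone antipode in step 5 is taken as the one that gives the 5S,10S series.

**Step 1**
Reactants: 1 geranyl acetate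
Product: 2 (2E,6E)-8-hydroxy-3,7-dimethylocta-2,6-dien-1-yl acetate
Conditions: SeO2 (0.3 equiv), t-BuOOH, salicylic acid (cat.), CH2Cl2, 0 °C to rt
Reagents that add atoms: selenium dioxide O=[Se]=O (oxygen carrier, substoichiometric); tert-butyl hydroperoxide CC(C)(C)OO
Why: Sharpless SeO2/t-BuOOH allylic oxidation (ene reaction, then 2,3-sigmatropic shift) hydroxylates only the (E)-methyl of the electron-rich terminal alkene because the acetoxy-bearing alkene is deactivated; no stereocentre is formed.

**Step 2**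
Reactants: 2 (2E,6E)-8-hydroxy-3,7-dimethylocta-2,6-dien-1-yl acetate
Product: 3 (2E,6E)-8-bromo-3,7-dimethylocta-2,6-dien-1-yl acetate
Conditions: CBr4, PPh3, CH2Cl2, 0 °C
Reagents that add atoms: carbon tetrabromide BrC(Br)(Br)Br
Why: Appel bromination of a primary allylic alcohol proceeds by SN2 displacement of the oxyphosphonium without touching the alkene geometry or the acetate.

**Step 3**
Reactants: 3 (2E,6E)-8-bromo-3,7-dimethylocta-2,6-dien-1-yl acetate; 4 2-(3-chloropropyl)-1,3-dioxolane
Product: 6 (2E,6E)-11-(1,3-dioxolan-2-yl)-3,7-dimethylundeca-2,6-dien-1-yl acetate, via Grignard reagent 5 (not isolated)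
Conditions: 4, Mg, THF, 60 °C; then 3, Li2CuCl4 (3 mol%), THF, −20 to 0 °C
Reagents that add atoms: none
Why: Kochi–Schlosser copper-catalysed Grignard coupling substitutes the primary allylic bromide (SN2, E geometry kept) much faster than the Grignard reagent attacks the acetate at low temperature.

**Step 4**
Reactants: 6 (2E,6E)-11-(1,3-dioxolan-2-yl)-3,7-dimethylundeca-2,6-dien-1-yl acetate
Product: 7 (2E,6E)-3,7-dimethyl-12-oxododeca-2,6-dien-1-yl acetate
Conditions: AcOH/H2O/THF, 45 °C
Reagents that add atoms: water O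
Why: mild acid-catalysed acetal hydrolysis frees the aldehyde while the allylic acetate and both trisubstituted alkenes survive.

**Step 5**
Reactants: 7 (2E,6E)-3,7-dimethyl-12-oxododeca-2,6-dien-1-yl acetate
Product: 8 bicyclic aldehyde (trans-decalin: 10β-CH3, 5α-H, 4α-CHO with 4β-H, exocyclic 8(17)-methylene, 9β-CH2OAc with 9α-H)
Conditions: (2S,5S)-2-tert-butyl-3-methyl-5-(1-naphthylmethyl)imidazolidin-4-one·TFA (30 mol%), Cu(OTf)2 (2.5 equiv), CF3CO2Na, TFA, i-PrCN/DME, rt
Reagents that add atoms: none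
Why: Proposed new method: the enamine of 7 is oxidized by Cu(OTf)2 to a radical cation whose α-carbon closes ring A 6-endo on the trisubstituted alkene through a chair transition state shielded on one face by the catalyst (sets C5 and C10 trans, 5S,10S), the tertiary C10 radical closes ring B 6-endo on the second alkene, and the C8 radical is oxidized by a second Cu(OTf)2 and loses a proton to the exocyclic alkene (endocyclic isomers converge in step 7); the closest known reactions are the aryl-terminated organo-SOMO polyene cyclization and Mn(OAc)3/Cu(OAc)2 oxidative radical polycyclizations that end in alkenes.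

**Step 6**
Reactants: 8 bicyclic aldehyde
Product: 9 11-acetoxy-12,13,14,15,16-pentanorlabd-8(17)-en-19-al (4α-CH3, 4β-CHO)
Conditions: KOtBu, MeI, THF, 0 °C
Reagents that add atoms: iodomethane CI
Why: C-methylation of the potassium enolate of an α-branched aldehyde occurs from the equatorial α face because the axial β face is blocked by the syn-axial C20 methyl, which leaves the formyl group axial (C19) and sets C4.

**Step 7**
Reactants: 9 11-acetoxy-12,13,14,15,16-pentanorlabd-8(17)-en-19-al
Product: 10 11-acetoxy-12,13,14,15,16-pentanorlabd-8-en-19-al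
Conditions: TsOH·H2O (10 mol%), PhH, 50 °C
Reagents that add atoms: none
Why: acid-catalysed alkene isomerization through the tertiary C8 cation funnels the exocyclic (and any 7-ene) isomer to the thermodynamically preferred tetrasubstituted 8-ene; no stereocentre is formed and C9 becomes trigonal.

**Step 8**
Reactants: 10 11-acetoxy-12,13,14,15,16-pentanorlabd-8-en-19-al
Product: 11 11-acetoxy-7-oxo-12,13,14,15,16-pentanorlabd-8-en-19-al
Conditions: CrO3, 3,5-dimethylpyrazole, CH2Cl2, −20 °C
Reagents that add atoms: chromium trioxide O=[Cr](=O)=O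
Why: Salmond allylic oxidation with the CrO3·3,5-dimethylpyrazole complex converts the ring allylic CH2 (C7) into the conjugated enone, while C11 is deactivated by its acetoxy group and the neopentyl aldehyde is inert under anhydrous conditions.

**Step 9**
Reactants: 11 11-acetoxy-7-oxo-12,13,14,15,16-pentanorlabd-8-en-19-al
Product: 12 11-acetoxy-12,13,14,15,16-pentanorlabd-8-ene-7β,19-diol
Conditions: NaBH4, CeCl3·7H2O, MeOH, −20 to 0 °C
Reagents that add atoms: none
Why: Luche reduction delivers hydride 1,2 to the enone from the α face (axial attack anti to C20, as for steroidal 4-en-3-ones) to set the equatorial 7β-alcohol, and also reduces the aldehyde to the C19 primary alcohol.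

**Step 10**
Reactants: 12 11-acetoxy-12,13,14,15,16-pentanorlabd-8-ene-7β,19-diol
Product: 13 12,13,14,15,16-pentanorlabd-8-ene-7β,11,19-triyl triacetate
Conditions: Ac2O, pyridine, DMAP (cat.), CH2Cl2, rt
Reagents that add atoms: acetic anhydride CC(=O)OC(C)=O
Why: DMAP-catalysed acylation gives the 7β-acetate needed as neighbouring group in step 15 and protects C19; no stereocentre changes.

**Step 11**
Reactants: 13 12,13,14,15,16-pentanorlabd-8-ene-7β,11,19-triyl triacetate; 14 2-methylprop-2-en-1-ol (methallyl alcohol)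
Product: 17 7β,19-diacetoxy-15-norlabda-8,13(16)-dien-14-ol, via dianion 15 (not isolated), via cuprate 16 (not isolated)
Conditions: 14, n-BuLi (2.1 equiv), TMEDA, Et2O/hexane, 0 °C to rt; CuI, THF, −78 °C; then 13, −78 to −30 °C; aq. NH4Cl
Reagents that add atoms: none
Why: allylic substitution by a lithium homocuprate replaces only the primary allylic acetate at C11 (SN2 outcome, since the γ-carbon is tetrasubstituted), because the C–O bond of the pseudo-equatorial 7β-acetate lies in the alkene plane and the other esters are inert to cuprates at low temperature; the symmetrical 2-substituted allyl nucleophile gives one product.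

**Step 12**
Reactants: 17 7β,19-diacetoxy-15-norlabda-8,13(16)-dien-14-ol
Product: 18 (13R)-7β,19-diacetoxy-13,16-epoxy-15-norlabd-8-en-14-ol
Conditions: Ti(OiPr)4 (10 mol%), D-(−)-diisopropyl tartrate (12 mol%), t-BuOOH, 4 Å MS, CH2Cl2, −20 °C
Reagents that add atoms: tert-butyl hydroperoxide CC(C)(C)OO
Why: Sharpless asymmetric epoxidation of the 2-substituted allylic alcohol sets C13 (13R) by reagent control with the D-tartrate, and the tetrasubstituted ring alkene, which has no free allylic hydroxyl, is not touched.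

**Step 13**
Reactants: 18 (13R)-7β,19-diacetoxy-13,16-epoxy-15-norlabd-8-en-14-ol
Product: 19 (13S)-7β,19-diacetoxy-13,16-epoxy-15-norlabd-8-en-14-al
Conditions: Dess–Martin periodinane, NaHCO3, CH2Cl2, rt
Reagents that add atoms: none
Why: Dess–Martin oxidation gives the non-enolizable α-quaternary epoxy aldehyde, so C13 cannot epimerize (the descriptor changes only through CIP priorities).

**Step 14**
Reactants: 19 (13S)-7β,19-diacetoxy-13,16-epoxy-15-norlabd-8-en-14-al
Product: 20 (13R)-7β,19-diacetoxy-13,16-epoxylabd-8-en-14-yne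
Conditions: TMSCHN2, n-BuLi, THF, −78 to 0 °C
Reagents that add atoms: trimethylsilyldiazomethane C[Si](C)(C)C=[N+]=[N-]
Why: Colvin homologation (addition of lithiated TMS-diazomethane, Peterson elimination, loss of N2 and 1,2-hydride shift of the alkylidene carbene) turns the aldehyde into the terminal alkyne under non-methanolic conditions that spare the acetates and the quaternary C13.

**Step 15**
Reactants: 20 (13R)-7β,19-diacetoxy-13,16-epoxylabd-8-en-14-yne
Product: 22 (13R)-8β,19-diacetoxy-13,16-epoxylabd-14-yne-7β,9α-diol, via diepoxide 21 (not isolated)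
Conditions: mCPBA, CH2Cl2, 0 °C; then PPTS (cat.), H2O, rt
Reagents that add atoms: 3-chloroperbenzoic acid OOC(=O)c1cccc(Cl)c1; water O
Why: Prilezhaev epoxidation from the less hindered α face gives 21, whose tetrasubstituted oxirane is opened at C8 with inversion by the neighbouring 7β-acetate (trans-diaxial Fürst–Plattner opening), and the 7β,8β-dioxolanium is hydrolysed through its orthoacid to the axial tertiary acetate (King–Allbutt rule), which sets 8β-OAc and 9α-OH while the less basic propargylic oxirane survives.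

**Step 16 (key step)**
Reactants: 22 (13R)-8β,19-diacetoxy-13,16-epoxylabd-14-yne-7β,9α-diol
Product: 24 (13S)-8β,19-diacetoxy-9α,13:15,16-diepoxylabd-14-en-7β-ol, via alkynyl diol 23 (not isolated)
Conditions: Ph3PAuNTf2 (5 mol%), 2,6-di-tert-butylpyridine (10 mol%), 4 Å MS, CH2Cl2, 0 °C to rt; Et3N quench
Reagents that add atoms: none
Why: Proposed new method: cationic Ph3PAu+ binds the alkyne and activates the adjacent 2,2-disubstituted oxirane, the axial tertiary 9α-OH opens it 5-exo at the propargylic C13 with inversion (13R oxirane to 13S ether, the only new stereocentre), the released C16 hydroxyl adds 5-endo-dig to the gold-bound alkyne and protodeauration gives the enol ether, while the hindered pyridine base suppresses acid-induced reopening to a furan; the closest known reactions are gold- and silver-catalysed alkynyl oxirane–alcohol cascades to 3-alkoxy-2,3-dihydrofurans and gold-catalysed cycloisomerization of but-3-yn-1-ols.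

**Step 17**
Reactants: 24 (13S)-8β,19-diacetoxy-9α,13:15,16-diepoxylabd-14-en-7β-ol
Product: 25 (13S)-8β,19-diacetoxy-9α,13:15,16-diepoxylabd-14-en-7-one
Conditions: SO3·pyridine, DMSO, i-Pr2NEt, CH2Cl2, 0 °C
Reagents that add atoms: none
Why: Parikh–Doering oxidation converts the secondary 7β-alcohol into the ketone under basic, acid-free conditions that the enol ether and the tertiary acetate tolerate; no stereocentre is affected.

**Step 18**
Reactants: 25 (13S)-8β,19-diacetoxy-9α,13:15,16-diepoxylabd-14-en-7-one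
Product: 26 (13S)-8β-acetoxy-19-hydroxy-9α,13:15,16-diepoxylabd-14-en-7-one (target)
Conditions: K2CO3 (0.5 equiv), MeOH, 0 °C
Reagents that add atoms: none
Why: base-catalysed transesterification (Zemplén-type methanolysis) removes the primary C19 acetate far faster than the very hindered tertiary α-keto acetate (as in 21- versus 17-acetates of corticoids); the ether at C9 rules out retro-aldol and the enol ether is stable to base.

**Compound list**
1 | geranyl acetate, (2E)-3,7-dimethylocta-2,6-dien-1-yl acetate | CC(=O)OC/C=C(C)/CCC=C(C)C | starting material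
2 | (2E,6E)-8-hydroxy-3,7-dimethylocta-2,6-dien-1-yl acetate | CC(=O)OC/C=C(C)/CC/C=C(C)/CO | intermediate
3 | (2E,6E)-8-bromo-3,7-dimethylocta-2,6-dien-1-yl acetate | CC(=O)OC/C=C(C)/CC/C=C(C)/CBr | intermediate
4 | 2-(3-chloropropyl)-1,3-dioxolane | ClCCCC1OCCO1 | starting material
5 | [3-(1,3-dioxolan-2-yl)propyl]magnesium chloride | Cl[Mg]CCCC1OCCO1 | intermediate
6 | (2E,6E)-11-(1,3-dioxolan-2-yl)-3,7-dimethylundeca-2,6-dien-1-yl acetate | CC(=O)OC/C=C(C)/CC/C=C(C)/CCCCC1OCCO1 | intermediate
7 | (2E,6E)-3,7-dimethyl-12-oxododeca-2,6-dien-1-yl acetate | CC(=O)OC/C=C(C)/CC/C=C(C)/CCCCC=O | intermediate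
8 | bicyclic aldehyde: trans-decalin, 10β-CH3, 5α-H, 4α-CHO (4β-H), 8(17)-methylene, 9β-CH2OAc (9α-H) | CC(=O)OC[C@H]1C(=C)CC[C@H]2[C@H](C=O)CCC[C@]12C | intermediate
9 | 11-acetoxy-12,13,14,15,16-pentanorlabd-8(17)-en-19-al (4α-CH3, 4β-CHO) | CC(=O)OC[C@H]1C(=C)CC[C@H]2[C@@](C)(C=O)CCC[C@]12C | intermediate
10 | 11-acetoxy-12,13,14,15,16-pentanorlabd-8-en-19-al | CC(=O)OCC1=C(C)CC[C@H]2[C@@](C)(C=O)CCC[C@]12C | intermediate
11 | 11-acetoxy-7-oxo-12,13,14,15,16-pentanorlabd-8-en-19-al | CC(=O)OCC1=C(C)C(=O)C[C@H]2[C@@](C)(C=O)CCC[C@]12C | intermediate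
12 | 11-acetoxy-12,13,14,15,16-pentanorlabd-8-ene-7β,19-diol | CC(=O)OCC1=C(C)[C@@H](O)C[C@H]2[C@@](C)(CO)CCC[C@]12C | intermediate
13 | 12,13,14,15,16-pentanorlabd-8-ene-7β,11,19-triyl triacetate | CC(=O)OCC1=C(C)[C@@H](OC(C)=O)C[C@H]2[C@@](C)(COC(C)=O)CCC[C@]12C | intermediate
14 | 2-methylprop-2-en-1-ol (methallyl alcohol) | CC(=C)CO | starting material
15 | lithium 2-(lithiomethyl)prop-2-en-1-olate (dianion) | [Li]CC(=C)CO[Li] | intermediate
16 | lithium bis[2-(lithiooxymethyl)prop-2-en-1-yl]cuprate | [Li+].[Li]OCC(=C)C[Cu-]CC(=C)CO[Li] | intermediate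
17 | 7β,19-diacetoxy-15-norlabda-8,13(16)-dien-14-ol | OCC(=C)CCC1=C(C)[C@@H](OC(C)=O)C[C@H]2[C@@](C)(COC(C)=O)CCC[C@]12C | intermediate
18 | (13R)-7β,19-diacetoxy-13,16-epoxy-15-norlabd-8-en-14-ol | OC[C@@]3(CO3)CCC1=C(C)[C@@H](OC(C)=O)C[C@H]2[C@@](C)(COC(C)=O)CCC[C@]12C | intermediate
19 | (13S)-7β,19-diacetoxy-13,16-epoxy-15-norlabd-8-en-14-al | O=C[C@@]3(CO3)CCC1=C(C)[C@@H](OC(C)=O)C[C@H]2[C@@](C)(COC(C)=O)CCC[C@]12C | intermediate
20 | (13R)-7β,19-diacetoxy-13,16-epoxylabd-8-en-14-yne | C#C[C@@]3(CO3)CCC1=C(C)[C@@H](OC(C)=O)C[C@H]2[C@@](C)(COC(C)=O)CCC[C@]12C | intermediate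
21 | (13R)-7β,19-diacetoxy-8α,9α:13,16-diepoxylabd-14-yne | CC(=O)O[C@H]1C[C@H]2[C@@](C)(COC(C)=O)CCC[C@]2(C)[C@]3(CC[C@]4(CO4)C#C)O[C@]13C | intermediate
22 | (13R)-8β,19-diacetoxy-13,16-epoxylabd-14-yne-7β,9α-diol | CC(=O)O[C@@]1(C)[C@@H](O)C[C@H]2[C@@](C)(COC(C)=O)CCC[C@]2(C)[C@@]1(O)CC[C@]3(CO3)C#C | intermediate
23 | (13S)-8β,19-diacetoxy-9α,13-epoxylabd-14-yne-7β,16-diol | CC(=O)O[C@@]1(C)[C@@H](O)C[C@H]2[C@@](C)(COC(C)=O)CCC[C@]2(C)[C@@]12CC[C@@](CO)(C#C)O2 | intermediate
24 | (13S)-8β,19-diacetoxy-9α,13:15,16-diepoxylabd-14-en-7β-ol | CC(=O)O[C@@]1(C)[C@@H](O)C[C@H]2[C@@](C)(COC(C)=O)CCC[C@]2(C)[C@@]12CC[C@@]1(C=COC1)O2 | intermediate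
25 | (13S)-8β,19-diacetoxy-9α,13:15,16-diepoxylabd-14-en-7-one | CC(=O)O[C@@]1(C)C(=O)C[C@H]2[C@@](C)(COC(C)=O)CCC[C@]2(C)[C@@]12CC[C@@]1(C=COC1)O2 | intermediate
26 | (13S)-8β-acetoxy-19-hydroxy-9α,13:15,16-diepoxylabd-14-en-7-one | CC(=O)O[C@@]1(C)C(=O)C[C@H]2[C@@](C)(CO)CCC[C@]2(C)[C@@]12CC[C@@]1(C=COC1)O2 | target

**Totals**
Total steps: 18. Longest linear sequence: 18 (1 to 26).

**Three steps most likely to fail**

Step 16 (gold double cyclization). The risk is that trace acid or the cationic gold reopens the 3-alkoxy-2,3-dihydrofuran to a 3-substituted furan with a free 9-OH, or that the oxirane opens by an SN1 path and C13 scrambles. The fallback sets out from 22 and returns at 24. Camphorsulfonic acid (cat.) in CH2Cl2 at 0 °C opens the oxirane by the 9α-OH alone and the alkynyl diol 23 is isolated; W(CO)6/Et3N in THF under irradiation then closes the dihydrofuran by endo-cycloisomerization through a tungsten vinylidene under basic conditions. The two rings are thus made in two mechanistically separate steps and no compound outside the list is needed (F0).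

Step 5 (organo-SOMO bicyclization with alkene termination). The risks are early oxidation of the C10 radical, Ritter or ester trapping of the C8 cation, and modest enantioselectivity. The fallback sets out from 3 and returns at 10. Li2CuCl4-catalysed coupling of 3 with the Grignard reagent of 2-(2-bromoethyl)-1,3-dioxolane gives the one-carbon-shorter acetal (2E,6E)-10-(1,3-dioxolan-2-yl)-3,7-dimethyldeca-2,6-dien-1-yl acetate F1, and aqueous AcOH gives (2E,6E)-3,7-dimethyl-11-oxoundeca-2,6-dien-1-yl acetate F2. Vinylmagnesium bromide at −78 °C gives the racemic allylic alcohol (2E,6E)-11-hydroxy-3,7-dimethyltrideca-2,6,12-trien-1-yl acetate F3. An enantioconvergent cationic polyene cyclization with [Ir(cod)Cl]2, a chiral phosphoramidite–olefin ligand and Zn(OTf)2 gives the 4α-vinyl 8(17)-ene decalin F4. TsOH isomerizes it to the 4α-vinyl 8-ene decalin F5, OsO4 (cat.)/NaIO4 cleaves only the monosubstituted vinyl group to the 4α-formyl 8-ene decalin F6, and KOtBu/MeI methylation gives 10.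

Step 15 (epoxidation with acetate-assisted opening). The risks are collapse of the orthoacid to the secondary instead of the tertiary acetate, later acyl migration, or opening at C9 with methyl migration. The fallback sets out from 20 and returns at 25; it gives up the acetate transfer and acetylates the tertiary alcohol late. After mCPBA and aqueous acid the crude product is equilibrated with Et3N/MeOH to the thermodynamically preferred secondary acetate (13R)-7β,19-diacetoxy-13,16-epoxylabd-14-yne-8β,9α-diol F7. Ph3PAuNTf2 with 2,6-di-tert-butylpyridine gives the spiro ether (13S)-7β,19-diacetoxy-9α,13:15,16-diepoxylabd-14-en-8β-ol F8, and K2CO3/MeOH gives (13S)-9α,13:15,16-diepoxylabd-14-ene-7β,8β,19-triol F9. Oppenauer oxidation (Al(OiPr)3, cyclohexanone, PhMe, 80 °C) oxidizes only the secondary alcohol to (13S)-8β,19-dihydroxy-9α,13:15,16-diepoxylabd-14-en-7-one F10. Ac2O/DMAP/Et3N at 40 °C then acetylates the primary and the tertiary hydroxyl to give 25.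

**Further compounds**
F0 | step 16 | none | none
F1 | step 5 | (2E,6E)-10-(1,3-dioxolan-2-yl)-3,7-dimethyldeca-2,6-dien-1-yl acetate | CC(=O)OC/C=C(C)/CC/C=C(C)/CCCC1OCCO1
F2 | step 5 | (2E,6E)-3,7-dimethyl-11-oxoundeca-2,6-dien-1-yl acetate | CC(=O)OC/C=C(C)/CC/C=C(C)/CCCC=O
F3 | step 5 | (2E,6E)-11-hydroxy-3,7-dimethyltrideca-2,6,12-trien-1-yl acetate (racemic) | CC(=O)OC/C=C(C)/CC/C=C(C)/CCCC(O)C=C
F4 | step 5 | 4α-vinyl analogue of 8 (4β-H, 8(17)-methylene, 9β-CH2OAc) | CC(=O)OC[C@H]1C(=C)CC[C@H]2[C@H](C=C)CCC[C@]12C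
F5 | step 5 | 4α-vinyl 8-ene decalin (4β-H, 9-CH2OAc) | CC(=O)OCC1=C(C)CC[C@H]2[C@H](C=C)CCC[C@]12C
F6 | step 5 | 4α-formyl 8-ene decalin (4β-H, 9-CH2OAc) | CC(=O)OCC1=C(C)CC[C@H]2[C@H](C=O)CCC[C@]12C
F7 | step 15 | (13R)-7β,19-diacetoxy-13,16-epoxylabd-14-yne-8β,9α-diol | O[C@@]1(C)[C@@H](OC(C)=O)C[C@H]2[C@@](C)(COC(C)=O)CCC[C@]2(C)[C@@]1(O)CC[C@]3(CO3)C#C
F8 | step 15 | (13S)-7β,19-diacetoxy-9α,13:15,16-diepoxylabd-14-en-8β-ol | O[C@@]1(C)[C@@H](OC(C)=O)C[C@H]2[C@@](C)(COC(C)=O)CCC[C@]2(C)[C@@]12CC[C@@]1(C=COC1)O2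
F9 | step 15 | (13S)-9α,13:15,16-diepoxylabd-14-ene-7β,8β,19-triol | O[C@@]1(C)[C@@H](O)C[C@H]2[C@@](C)(CO)CCC[C@]2(C)[C@@]12CC[C@@]1(C=COC1)O2
F10 | step 15 | (13S)-8β,19-dihydroxy-9α,13:15,16-diepoxylabd-14-en-7-one | O[C@@]1(C)C(=O)C[C@H]2[C@@](C)(CO)CCC[C@]2(C)[C@@]12CC[C@@]1(C=COC1)O2
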